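**Retrosynthetic overview**
- The target comes from its bis(benzyl ether) by a final BCl3 debenzylation; the seven-membered lactone is opened at the acyl–O6 bond to a seco acid, so lactonisation is the last ring closure.
- The diaryl ether C–O7 bond is cut to a ring B phenol (chromanone with free 7-OH, O6 as allyl ether, O8 as benzyl ether) and a ring A aryl fluoride flanked by formyl and allyl ester groups (SNAr).
- The chromanone ring comes from the key C2–C3 bond formation: intermolecular aldol condensation of an o-hydroxyacetophenone with acetone, then oxa-Michael closure; O6 is added afterwards by bromination, borylation and oxidation.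
- The acetophenone comes from 5-methylpyrogallol (acylation, then O4 as MOM and O3 as benzyl by stepwise selective alkylation); ring A comes from 3,5-difluorotoluene (formylation between the fluorines, one F to OBn, bromination, carbonylation).
- Ring order: pyranone ring of the chromanone first, then the diaryl ether, then the dioxepinone lactone ring.

Assumption: the target has no stereocentre (C2 of the chromanone bears two methyl groups), so it is achiral and no stereocontrol is needed.

**Route**

Step 1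
Reactants: 1 3,5-difluorotoluene
Product: 3 2,6-difluoro-4-methylbenzaldehyde, via aryllithium 2 (not isolated)
Conditions: n-BuLi, THF, −78 °C; then DMF, −78 °C → rt; aq. HCl
Reagents that add atoms: N,N-dimethylformamide (CN(C)C=O)
Why: Directed ortho-lithiation removes only the C–H flanked by both fluorines, which is by far the most acidic, and the aryllithium is formylated by DMF (Bouveault formylation).

Step 2
Reactants: 3 2,6-difluoro-4-methylbenzaldehyde
Product: 4 2-(benzyloxy)-6-fluoro-4-methylbenzaldehyde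
Conditions: BnOH (1.0 equiv), NaH, THF, 0 °C → rt
Reagents that add atoms: benzyl alcohol (OCc1ccccc1)
Why: Nucleophilic aromatic substitution of a fluoride ortho to the formyl group by benzyloxide stops after one exchange because the substrate is symmetric and the new alkoxy group deactivates the ring.

Step 3
Reactants: 4 2-(benzyloxy)-6-fluoro-4-methylbenzaldehyde
Product: 5 6-(benzyloxy)-3-bromo-2-fluoro-4-methylbenzaldehyde
Conditions: NBS, DMF, rt
Reagents that add atoms: N-bromosuccinimide (O=C1CCC(=O)N1Br)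
Why: Electrophilic aromatic bromination goes para to the strongly donating benzyloxy group, at the less hindered site between F and CH3 and meta to the aldehyde.

Step 4
Reactants: 5 6-(benzyloxy)-3-bromo-2-fluoro-4-methylbenzaldehyde
Product: 6 4-(benzyloxy)-2-fluoro-3-formyl-6-methylbenzoic acid
Conditions: Pd(OAc)2 (cat.), Xantphos, CO (1 atm), Et3N, dioxane/H2O, 90 °C; then aq. HCl
Reagents that add atoms: carbon monoxide ([C-]#[O+]); water (O)
Why: Palladium-catalysed hydroxycarbonylation (oxidative addition, CO insertion, hydrolysis of the acylpalladium) turns the aryl bromide into the acid while the aldehyde, aryl fluoride and benzyl ether are inert.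

Step 5
Reactants: 6 4-(benzyloxy)-2-fluoro-3-formyl-6-methylbenzoic acid
Product: 7 allyl 4-(benzyloxy)-2-fluoro-3-formyl-6-methylbenzoate
Conditions: allyl bromide, KHCO3, DMF, rt
Reagents that add atoms: allyl bromide (C=CCBr)
Why: SN2 O-alkylation of the carboxylate is insensitive to the hindrance around the acyl carbon, and the mild base leaves the activated fluoride untouched.

Step 6
Reactants: 8 5-methylpyrogallol (5-methylbenzene-1,2,3-triol)
Product: 9 1-(2,3,4-trihydroxy-6-methylphenyl)ethanone
Conditions: Ac2O, ZnCl2, AcOH, 140 °C; then H2O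
Reagents that add atoms: acetic anhydride (CC(=O)OC(C)=O)
Why: Nencki (Friedel–Crafts) acylation of the electron-rich triol gives one regioisomer because the two free ring positions are equivalent.

Step 7
Reactants: 9 1-(2,3,4-trihydroxy-6-methylphenyl)ethanone
Product: 10 1-[2,3-dihydroxy-4-(methoxymethoxy)-6-methylphenyl]ethanone
Conditions: MOMCl (1.05 equiv), i-Pr2NEt, THF, 0 °C
Reagents that add atoms: chloromethyl methyl ether (COCCl)
Why: Selective O-alkylation occurs at the 4-OH, which is para to the acetyl group and therefore the most acidic and least hindered, while the 2-OH is chelated to the carbonyl.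

Step 8
Reactants: 10 1-[2,3-dihydroxy-4-(methoxymethoxy)-6-methylphenyl]ethanone
Product: 11 1-[3-(benzyloxy)-2-hydroxy-4-(methoxymethoxy)-6-methylphenyl]ethanone
Conditions: BnBr (1.1 equiv), K2CO3, acetone, 50 °C
Reagents that add atoms: benzyl bromide (BrCc1ccccc1)
Why: Williamson etherification takes the free 3-OH, whereas the 2-OH stays hydrogen-bonded to the ketone and unreactive.

Step 9
Reactants: 11 1-[3-(benzyloxy)-2-hydroxy-4-(methoxymethoxy)-6-methylphenyl]ethanone; 12 acetone
Product: 15 8-(benzyloxy)-7-(methoxymethoxy)-2,2,5-trimethylchroman-4-one, via β-hydroxy ketone 13 (not isolated), via enone 14 (not isolated)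
Conditions: acetone (excess), pyrrolidine, EtOH, 60 °C
Reagents that add atoms: none
Why: In this Kabbe chromanone synthesis a pyrrolidine-mediated intermolecular aldol condensation of the methyl ketone with acetone forms the C2–C3 bond and the ortho phenol then closes the ring by oxa-Michael addition, creating no stereocentre because C2 carries two methyl groups.

Step 10
Reactants: 15 8-(benzyloxy)-7-(methoxymethoxy)-2,2,5-trimethylchroman-4-one
Product: 16 8-(benzyloxy)-6-bromo-7-(methoxymethoxy)-2,2,5-trimethylchroman-4-one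
Conditions: NBS, DMF, 0 °C → rt
Reagents that add atoms: N-bromosuccinimide (O=C1CCC(=O)N1Br)
Why: Electrophilic aromatic bromination can only take C6, the single free ring position, which is activated by the para ring oxygen and the ortho 7-alkoxy group.

Step 11
Reactants: 16 8-(benzyloxy)-6-bromo-7-(methoxymethoxy)-2,2,5-trimethylchroman-4-one
Product: 17 8-(benzyloxy)-7-(methoxymethoxy)-2,2,5-trimethyl-6-(4,4,5,5-tetramethyl-1,3,2-dioxaborolan-2-yl)chroman-4-one
Conditions: B2pin2, Pd2(dba)3 (cat.), XPhos, KOAc, dioxane, 100 °C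
Reagents that add atoms: bis(pinacolato)diboron (CC1(C)OB(OC1(C)C)B1OC(C)(C)C(C)(C)O1)
Why: Miyaura borylation with a bulky biarylphosphine ligand copes with the di-ortho-substituted bromide, and the weak acetate base leaves the ketone and ethers alone.

Step 12
Reactants: 17 the C6 pinacol boronate
Product: 18 8-(benzyloxy)-6-hydroxy-7-(methoxymethoxy)-2,2,5-trimethylchroman-4-one
Conditions: 30% H2O2, NaOH, THF/H2O, 0 °C; Na2S2O3 quench
Reagents that add atoms: hydrogen peroxide (OO)
Why: Oxidation of the arylboronate (aryl migration from boron to oxygen in the hydroperoxide adduct) puts the hydroxyl exactly where the boron was.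

Step 13
Reactants: 18 8-(benzyloxy)-6-hydroxy-7-(methoxymethoxy)-2,2,5-trimethylchroman-4-one
Product: 19 6-(allyloxy)-8-(benzyloxy)-7-(methoxymethoxy)-2,2,5-trimethylchroman-4-one
Conditions: allyl bromide, K2CO3, DMF, rt
Reagents that add atoms: allyl bromide (C=CCBr)
Why: Williamson O-allylation of the only free phenol gives an ether that cannot migrate to a neighbouring oxygen under the later basic coupling.

Step 14
Reactants: 19 6-(allyloxy)-8-(benzyloxy)-7-(methoxymethoxy)-2,2,5-trimethylchroman-4-one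
Product: 20 6-(allyloxy)-8-(benzyloxy)-7-hydroxy-2,2,5-trimethylchroman-4-one
Conditions: 2 M HCl, THF, 45 °C
Reagents that add atoms: none
Why: Acid hydrolysis of the MOM acetal frees only O7, since allyl ether, benzyl ether and chromanone are stable to dilute acid.

Step 15
Reactants: 20 6-(allyloxy)-8-(benzyloxy)-7-hydroxy-2,2,5-trimethylchroman-4-one; 7 allyl 4-(benzyloxy)-2-fluoro-3-formyl-6-methylbenzoate
Product: 21 allyl 2-{[6-(allyloxy)-8-(benzyloxy)-2,2,5-trimethyl-4-oxochroman-7-yl]oxy}-4-(benzyloxy)-3-formyl-6-methylbenzoate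
Conditions: Cs2CO3, DMF, 70 °C, argon
Reagents that add atoms: none
Why: Nucleophilic aromatic substitution of the fluoride, activated by the ortho formyl and ortho ester groups, by the only free phenoxide (O7) fixes the diaryl ether regiochemistry without ambiguity.

Step 16
Reactants: 21 the diaryl ether bis-allyl compound
Product: 22 4-(benzyloxy)-2-{[8-(benzyloxy)-6-hydroxy-2,2,5-trimethyl-4-oxochroman-7-yl]oxy}-3-formyl-6-methylbenzoic acid
Conditions: Pd(PPh3)4 (cat.), morpholine, THF, rt; then dilute HCl wash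
Reagents that add atoms: none
Why: Tsuji–Trost deallylation ionises both the allyl ester and the allyl aryl ether and morpholine traps the π-allyl fragments, leaving benzyl ethers, aldehyde and ketone intact.

Step 17
Reactants: 22 the seco acid
Product: 24 bis(benzyl ether) of the target depsidone, via mixed anhydride 23 (not isolated)
Conditions: (CF3CO)2O, toluene, rt, high dilution
Reagents that add atoms: none
Why: Lactonisation through the mixed trifluoroacetic anhydride activates the hindered acid, and the seven-membered ring can only close onto O6 because it is the sole free hydroxyl.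

Step 18
Reactants: 24 bis(benzyl ether) of the target depsidone
Product: 25 target depsidone CNP0271978.0
Conditions: BCl3, pentamethylbenzene, CH2Cl2, −78 °C; then MeOH/H2O
Reagents that add atoms: none
Why: Lewis-acid debenzylation with pentamethylbenzene as benzyl cation scavenger cleaves both aryl benzyl ethers at low temperature without touching the aryl lactone, aldehyde or chromanone.

**Compound list**
1 | 3,5-difluorotoluene | Cc1cc(F)cc(F)c1 | starting material
2 | (2,6-difluoro-4-methylphenyl)lithium | [Li]c1c(F)cc(C)cc1F | intermediate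
3 | 2,6-difluoro-4-methylbenzaldehyde | Cc1cc(F)c(C=O)c(F)c1 | intermediate
4 | 2-(benzyloxy)-6-fluoro-4-methylbenzaldehyde | Cc1cc(F)c(C=O)c(OCc2ccccc2)c1 | intermediate
5 | 6-(benzyloxy)-3-bromo-2-fluoro-4-methylbenzaldehyde | Cc1cc(OCc2ccccc2)c(C=O)c(F)c1Br | intermediate
6 | 4-(benzyloxy)-2-fluoro-3-formyl-6-methylbenzoic acid | Cc1cc(OCc2ccccc2)c(C=O)c(F)c1C(=O)O | intermediate
7 | allyl 4-(benzyloxy)-2-fluoro-3-formyl-6-methylbenzoate | Cc1cc(OCc2ccccc2)c(C=O)c(F)c1C(=O)OCC=C | intermediate
8 | 5-methylpyrogallol (5-methylbenzene-1,2,3-triol) | Cc1cc(O)c(O)c(O)c1 | starting material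
9 | 1-(2,3,4-trihydroxy-6-methylphenyl)ethanone | CC(=O)c1c(C)cc(O)c(O)c1O | intermediate
10 | 1-[2,3-dihydroxy-4-(methoxymethoxy)-6-methylphenyl]ethanone | CC(=O)c1c(C)cc(OCOC)c(O)c1O | intermediate
11 | 1-[3-(benzyloxy)-2-hydroxy-4-(methoxymethoxy)-6-methylphenyl]ethanone | CC(=O)c1c(C)cc(OCOC)c(OCc2ccccc2)c1O | intermediate
12 | acetone | CC(C)=O | starting material
13 | 1-[3-(benzyloxy)-2-hydroxy-4-(methoxymethoxy)-6-methylphenyl]-3-hydroxy-3-methylbutan-1-one | CC(C)(O)CC(=O)c1c(C)cc(OCOC)c(OCc2ccccc2)c1O | intermediate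
14 | 1-[3-(benzyloxy)-2-hydroxy-4-(methoxymethoxy)-6-methylphenyl]-3-methylbut-2-en-1-one | CC(C)=CC(=O)c1c(C)cc(OCOC)c(OCc2ccccc2)c1O | intermediate
15 | 8-(benzyloxy)-7-(methoxymethoxy)-2,2,5-trimethylchroman-4-one | Cc1cc(OCOC)c(OCc2ccccc2)c2c1C(=O)CC(C)(C)O2 | intermediate
16 | 8-(benzyloxy)-6-bromo-7-(methoxymethoxy)-2,2,5-trimethylchroman-4-one | Cc1c(Br)c(OCOC)c(OCc2ccccc2)c2c1C(=O)CC(C)(C)O2 | intermediate
17 | 8-(benzyloxy)-7-(methoxymethoxy)-2,2,5-trimethyl-6-(4,4,5,5-tetramethyl-1,3,2-dioxaborolan-2-yl)chroman-4-one | Cc1c(B3OC(C)(C)C(C)(C)O3)c(OCOC)c(OCc2ccccc2)c2c1C(=O)CC(C)(C)O2 | intermediate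
18 | 8-(benzyloxy)-6-hydroxy-7-(methoxymethoxy)-2,2,5-trimethylchroman-4-one | Cc1c(O)c(OCOC)c(OCc2ccccc2)c2c1C(=O)CC(C)(C)O2 | intermediate
19 | 6-(allyloxy)-8-(benzyloxy)-7-(methoxymethoxy)-2,2,5-trimethylchroman-4-one | Cc1c(OCC=C)c(OCOC)c(OCc2ccccc2)c2c1C(=O)CC(C)(C)O2 | intermediate
20 | 6-(allyloxy)-8-(benzyloxy)-7-hydroxy-2,2,5-trimethylchroman-4-one | Cc1c(OCC=C)c(O)c(OCc2ccccc2)c2c1C(=O)CC(C)(C)O2 | intermediate
21 | allyl 2-{[6-(allyloxy)-8-(benzyloxy)-2,2,5-trimethyl-4-oxochroman-7-yl]oxy}-4-(benzyloxy)-3-formyl-6-methylbenzoate | Cc1cc(OCc2ccccc2)c(C=O)c(Oc3c(OCC=C)c(C)c4C(=O)CC(C)(C)Oc4c3OCc5ccccc5)c1C(=O)OCC=C | intermediate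
22 | 4-(benzyloxy)-2-{[8-(benzyloxy)-6-hydroxy-2,2,5-trimethyl-4-oxochroman-7-yl]oxy}-3-formyl-6-methylbenzoic acid | Cc1cc(OCc2ccccc2)c(C=O)c(Oc3c(O)c(C)c4C(=O)CC(C)(C)Oc4c3OCc5ccccc5)c1C(=O)O | intermediate
23 | mixed anhydride of acid 22 with trifluoroacetic acid | Cc1cc(OCc2ccccc2)c(C=O)c(Oc3c(O)c(C)c4C(=O)CC(C)(C)Oc4c3OCc5ccccc5)c1C(=O)OC(=O)C(F)(F)F | intermediate
24 | bis(benzyl ether) of the target depsidone (benzyl on the ring A phenol and on O-8 of the chromanone; lactone from the ring A carboxyl to O-6) | Cc1cc(OCc2ccccc2)c(C=O)c2c1C(=O)Oc1c(C)c3c(c(OCc4ccccc4)c1O2)OC(C)(C)CC3=O | intermediate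
25 | target depsidone CNP0271978.0 (achiral) | Cc1cc(O)c(C=O)c2c1C(=O)Oc1c(C)c3c(c(O)c1O2)OC(C)(C)CC3=O | target

**Step count**
Total: 18 steps. Longest linear sequence: 13 steps (8 to 25, steps 6–18). The ring A branch (steps 1–5) joins at step 15.

**Three steps most likely to fail, with fallbacks**

Step 15 (intermolecular SNAr giving a tetra-ortho-substituted diaryl ether from two hindered partners). The fallback forms the ester first and closes the ether intramolecularly. It sets out from phenol 18 and acid 6 and comes back at 24. Acid 6 is converted with (COCl)2 and catalytic DMF in CH2Cl2 into 4-(benzyloxy)-2-fluoro-3-formyl-6-methylbenzoyl chloride F1. F1 acylates the only free hydroxyl of 18 (Et3N, DMAP, CH2Cl2) to give 8-(benzyloxy)-7-(methoxymethoxy)-2,2,5-trimethyl-4-oxochroman-6-yl 4-(benzyloxy)-2-fluoro-3-formyl-6-methylbenzoate F2. Dilute HCl in THF removes the MOM group to give the 7-hydroxy ester 8-(benzyloxy)-7-hydroxy-2,2,5-trimethyl-4-oxochroman-6-yl 4-(benzyloxy)-2-fluoro-3-formyl-6-methylbenzoate F3. K2CO3 in DMF at 40 °C under high dilution then closes the seven-membered ring by intramolecular SNAr to give 24. If the acyl group shifts to O7, the equilibrium still strongly favours the O6 ester, because the O7 phenoxide (para to the ketone) is the more stabilised anion, and O8 is blocked as its benzyl ether.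

Step 11 (borylation of a bromide flanked by CH3 and OMOM). The fallback installs O6 before the chromanone ring is made, by way of a quinone. It sets out from 11 and comes back at 19.
- Phenol 11 is oxidised at its free para position with K2NO(SO3)2 in buffered aqueous acetone to the quinone 2-acetyl-6-(benzyloxy)-5-(methoxymethoxy)-3-methylcyclohexa-2,5-diene-1,4-dione F4.
- Na2S2O4 reduces F4 to the hydroquinone 1-[3-(benzyloxy)-2,5-dihydroxy-4-(methoxymethoxy)-6-methylphenyl]ethanone F5.
- Allyl bromide and K2CO3 in acetone alkylate only the non-chelated 5-OH to give 1-[5-(allyloxy)-3-(benzyloxy)-2-hydroxy-4-(methoxymethoxy)-6-methylphenyl]ethanone F6.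
- The same acetone/pyrrolidine condensation as in step 9 then runs through the β-hydroxy ketone 1-[5-(allyloxy)-3-(benzyloxy)-2-hydroxy-4-(methoxymethoxy)-6-methylphenyl]-3-hydroxy-3-methylbutan-1-one F7 and the enone 1-[5-(allyloxy)-3-(benzyloxy)-2-hydroxy-4-(methoxymethoxy)-6-methylphenyl]-3-methylbut-2-en-1-one F8 to give 19 directly.

Step 4 (palladium-catalysed hydroxycarbonylation of a di-ortho-substituted bromide bearing a free aldehyde). The fallback uses organolithium carboxylation. It sets out from 5 and comes back at 6. HC(OMe)3 with catalytic TsOH in MeOH gives the acetal 1-(benzyloxy)-4-bromo-2-(dimethoxymethyl)-3-fluoro-5-methylbenzene F9. Bromine–lithium exchange with n-BuLi in THF at −78 °C gives [4-(benzyloxy)-3-(dimethoxymethyl)-2-fluoro-6-methylphenyl]lithium F10. CO2 traps F10 as 4-(benzyloxy)-3-(dimethoxymethyl)-2-fluoro-6-methylbenzoic acid F11, and the aqueous HCl work-up hydrolyses the acetal to give 6.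

**Further compounds**
F1 | step 15 | 4-(benzyloxy)-2-fluoro-3-formyl-6-methylbenzoyl chloride | Cc1cc(OCc2ccccc2)c(C=O)c(F)c1C(Cl)=O
F2 | step 15 | 8-(benzyloxy)-7-(methoxymethoxy)-2,2,5-trimethyl-4-oxochroman-6-yl 4-(benzyloxy)-2-fluoro-3-formyl-6-methylbenzoate | Cc1cc(OCc2ccccc2)c(C=O)c(F)c1C(=O)Oc3c(C)c4C(=O)CC(C)(C)Oc4c(OCc5ccccc5)c3OCOC
F3 | step 15 | 8-(benzyloxy)-7-hydroxy-2,2,5-trimethyl-4-oxochroman-6-yl 4-(benzyloxy)-2-fluoro-3-formyl-6-methylbenzoate | Cc1cc(OCc2ccccc2)c(C=O)c(F)c1C(=O)Oc3c(C)c4C(=O)CC(C)(C)Oc4c(OCc5ccccc5)c3O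
F4 | step 11 | 2-acetyl-6-(benzyloxy)-5-(methoxymethoxy)-3-methylcyclohexa-2,5-diene-1,4-dione | CC(=O)C1=C(C)C(=O)C(OCOC)=C(OCc2ccccc2)C1=O
F5 | step 11 | 1-[3-(benzyloxy)-2,5-dihydroxy-4-(methoxymethoxy)-6-methylphenyl]ethanone | CC(=O)c1c(C)c(O)c(OCOC)c(OCc2ccccc2)c1O
F6 | step 11 | 1-[5-(allyloxy)-3-(benzyloxy)-2-hydroxy-4-(methoxymethoxy)-6-methylphenyl]ethanone | CC(=O)c1c(C)c(OCC=C)c(OCOC)c(OCc2ccccc2)c1O
F7 | step 11 | 1-[5-(allyloxy)-3-(benzyloxy)-2-hydroxy-4-(methoxymethoxy)-6-methylphenyl]-3-hydroxy-3-methylbutan-1-one | CC(C)(O)CC(=O)c1c(C)c(OCC=C)c(OCOC)c(OCc2ccccc2)c1O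
F8 | step 11 | 1-[5-(allyloxy)-3-(benzyloxy)-2-hydroxy-4-(methoxymethoxy)-6-methylphenyl]-3-methylbut-2-en-1-one | CC(C)=CC(=O)c1c(C)c(OCC=C)c(OCOC)c(OCc2ccccc2)c1O
F9 | step 4 | 1-(benzyloxy)-4-bromo-2-(dimethoxymethyl)-3-fluoro-5-methylbenzene | Cc1cc(OCc2ccccc2)c(C(OC)OC)c(F)c1Br
F10 | step 4 | [4-(benzyloxy)-3-(dimethoxymethyl)-2-fluoro-6-methylphenyl]lithium | Cc1cc(OCc2ccccc2)c(C(OC)OC)c(F)c1[Li]
F11 | step 4 | 4-(benzyloxy)-3-(dimethoxymethyl)-2-fluoro-6-methylbenzoic acid | Cc1cc(OCc2ccccc2)c(C(OC)OC)c(F)c1C(=O)O
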